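**Strategy**

Everything rests on cutting two neighbouring bonds of ring A (dimethoxy ring, C1 at the bridge) at once: the C3–O bond of one methoxyl and the C4–CH2 bond of the prenyl group. Because C4 is also flanked by the C5 methoxyl, a C3–C4 aryne is polarized so that an ether oxygen adds at C3 and carbon arrives at C4; with 3-methoxy-3-methylbut-1-ene the aryl oxonium should pass its allyl unit to C4 with allylic transposition, installing methoxyl and prenyl in one operation. The precursor is the complete bibenzyl as an ortho-silyl aryl triflate, with O4' of ring B as SEM ether and O3' as MOM ether, so that the acetate position is fixed by the sequence.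

Key step: step 11

Remark on the chemistry (numbering, abbreviations, design assumption): ring B is the trioxygenated ring (C1' at the bridge, C2' OMe, C3' OH, C4' OAc). MOM = methoxymethyl; SEM = 2-(trimethylsilyl)ethoxymethyl. The two catechol oxygens are protected differently because SEM is expected to be inert to CsF at 40 °C but cleaved by hot TBAF, while MOM is inert to fluoride; this removes the need for a site-selective acetylation of a free catechol. The target has no stereocenter and no stereogenic double bond.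

**Route**

Step 1
Reactants: 1 2,3,4-trihydroxybenzaldehyde
Product: 2 2,3-dihydroxy-4-(SEM-oxy)benzaldehyde
Conditions: SEMCl (1.05 equiv), K2CO3 (1.0 equiv), acetone, 0 °C → rt
Reagents that add atoms: 2-(trimethylsilyl)ethoxymethyl chloride, C[Si](C)(C)CCOCCl
Why: Williamson-type O-alkylation in which one equivalent of mild base ionizes mainly the most acidic phenol, the 4-hydroxyl para to the formyl group, while the 2-hydroxyl is held in a hydrogen bond to the carbonyl, the same discrimination that allows 4-O-monobenzylation of this aldehyde.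

Step 2
Reactants: 2 2,3-dihydroxy-4-(SEM-oxy)benzaldehyde
Product: 3 2-hydroxy-3-(MOM-oxy)-4-(SEM-oxy)benzaldehyde
Conditions: NaH (2.1 equiv), THF/DMF, 0 °C; MOMCl (1.0 equiv), 0 °C
Reagents that add atoms: chloromethyl methyl ether, COCCl
Why: Williamson O-alkylation of the dianion, in which the C3 phenoxide is neither delocalized into the aldehyde nor chelated by sodium and is therefore the more nucleophilic oxygen, the known behaviour of 2,3-dihydroxybenzaldehyde dianions, so one equivalent of MOMCl should go on O3.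

Step 3
Reactants: 3 2-hydroxy-3-(MOM-oxy)-4-(SEM-oxy)benzaldehyde
Product: 4 2-methoxy-3-(MOM-oxy)-4-(SEM-oxy)benzaldehyde
Conditions: MeI, K2CO3, DMF, 40 °C
Reagents that add atoms: iodomethane, CI
Why: Williamson methylation of the last, hydrogen-bonded phenol under warm carbonate/DMF conditions, to which both acetals are stable.

Step 4
Reactants: 4 2-methoxy-3-(MOM-oxy)-4-(SEM-oxy)benzaldehyde
Product: 5 1-ethenyl-2-methoxy-3-(MOM-oxy)-4-(SEM-oxy)benzene
Conditions: Ph3PCH3Br, KOt-Bu, THF, 0 °C → rt
Reagents that add atoms: methyltriphenylphosphonium bromide, C[P+](c1ccccc1)(c1ccccc1)c1ccccc1.[Br-]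
Why: Wittig methylenation of an aromatic aldehyde with the non-stabilized ylide, which leaves acetals and aryl ethers untouched; the electron-rich styrene is used without storage.

Step 5
Reactants: 6 3-bromo-5-methoxyphenol
Product: 7 3-bromo-5-methoxyphenyl N,N-diethylcarbamate
Conditions: Et2NCOCl, K2CO3, MeCN, 80 °C
Reagents that add atoms: N,N-diethylcarbamoyl chloride, CCN(CC)C(=O)Cl
Why: O-carbamoylation of the phenoxide (acyl substitution) masks the phenol for the cross-coupling and installs the directing group for the later ortho-lithiation.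

Step 6
Reactants: 5 1-ethenyl-2-methoxy-3-(MOM-oxy)-4-(SEM-oxy)benzene; 7 3-bromo-5-methoxyphenyl N,N-diethylcarbamate
Product: 9 3-methoxy-5-{2-[2-methoxy-3-(MOM-oxy)-4-(SEM-oxy)phenyl]ethyl}phenyl N,N-diethylcarbamate, via alkyl-9-BBN adduct 8 (not isolated)
Conditions: 9-BBN, THF, 0 °C → rt; then 7, Pd(dppf)Cl2 (3 mol%), aq K3PO4, DMF, 60 °C
Reagents that add atoms: none
Why: Anti-Markovnikov hydroboration of the styrene with 9-BBN followed by B-alkyl Suzuki–Miyaura coupling with the aryl bromide forms the aryl–CH2 bond of the bibenzyl, and the diethylcarbamate, the acetals and the alkylsilane tolerate aqueous phosphate and zerovalent palladium.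

Step 7
Reactants: 9 3-methoxy-5-{2-[2-methoxy-3-(MOM-oxy)-4-(SEM-oxy)phenyl]ethyl}phenyl N,N-diethylcarbamate
Product: 11 3-methoxy-5-{2-[2-methoxy-3-(MOM-oxy)-4-(SEM-oxy)phenyl]ethyl}-2-(trimethylsilyl)phenyl N,N-diethylcarbamate, via ortho-lithiated carbamate 10 (not isolated)
Conditions: s-BuLi (1.15 equiv), TMEDA, THF, −78 °C; TMSCl, −78 °C → rt
Reagents that add atoms: chlorotrimethylsilane, C[Si](C)(C)Cl
Why: Directed ortho-metalation at the ring A carbon between the carbamate and the methoxyl, which is doubly activated and lithiated fastest at −78 °C where the anionic Fries shift is frozen, followed by silylation; the small excess of base should leave ring B (only the weaker acetal directors) and the benzylic positions alone.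

Step 8
Reactants: 11 3-methoxy-5-{2-[2-methoxy-3-(MOM-oxy)-4-(SEM-oxy)phenyl]ethyl}-2-(trimethylsilyl)phenyl N,N-diethylcarbamate
Product: 12 3-methoxy-5-{2-[2-methoxy-3-(MOM-oxy)-4-(SEM-oxy)phenyl]ethyl}-2-(trimethylsilyl)phenol
Conditions: LiAlH4, THF, 0 → 65 °C; then H2O, aq NaOH
Reagents that add atoms: none
Why: Hydride reduction of the O-aryl carbamate expels the phenoxide and takes the carbamoyl carbon down to an N-methyl group, while the aryl–silicon bond, the acetals and the ethers are inert to LiAlH4.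

Step 9
Reactants: 12 3-methoxy-5-{2-[2-methoxy-3-(MOM-oxy)-4-(SEM-oxy)phenyl]ethyl}-2-(trimethylsilyl)phenol
Product: 13 3-methoxy-5-{2-[2-methoxy-3-(MOM-oxy)-4-(SEM-oxy)phenyl]ethyl}-2-(trimethylsilyl)phenyl trifluoromethanesulfonate
Conditions: PhNTf2, DBU, MeCN, rt
Reagents that add atoms: N-phenylbis(trifluoromethanesulfonimide), O=S(=O)(N(c1ccccc1)S(=O)(=O)C(F)(F)F)C(F)(F)F
Why: O-triflation of the hindered phenoxide by sulfonyl transfer from the mild donor PhNTf2, which, unlike triflic anhydride, cannot activate the acetals, gives the ortho-silyl aryl triflate.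

Step 10
Reactants: 14 2-methylbut-3-en-2-ol
Product: 15 3-methoxy-3-methylbut-1-ene
Conditions: KOH (powder), MeI, DMSO, rt; distillation
Reagents that add atoms: iodomethane, CI
Why: Williamson methylation of the tertiary alkoxide in DMSO, from which the volatile ether is distilled and then dried before use.

Step 11
Reactants: 13 3-methoxy-5-{2-[2-methoxy-3-(MOM-oxy)-4-(SEM-oxy)phenyl]ethyl}-2-(trimethylsilyl)phenyl trifluoromethanesulfonate; 15 3-methoxy-3-methylbut-1-ene
Product: 18 1,3-dimethoxy-5-{2-[2-methoxy-3-(MOM-oxy)-4-(SEM-oxy)phenyl]ethyl}-2-(3-methylbut-2-en-1-yl)benzene, via aryne 16 (not isolated), via aryl oxonium zwitterion 17 (not isolated)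
Conditions: CsF (3 equiv), 18-crown-6, 15 as solvent (0.05 M), 40 °C
Reagents that add atoms: none
Why: Proposed new method: fluoride attack on the trimethylsilyl group of 13 expels triflate and gives aryne 16, whose triple bond is polarized by the inductively withdrawing C5 methoxyl so that the ether oxygen of 15 adds at C3 (remote from that methoxyl and sterically open) and the aryl anion develops at C4. In zwitterion 17 the C4 anion, C3, the oxonium oxygen and the three carbons of the 1,1-dimethylallyl group form a six-atom array, and a charge-accelerated [3,3] shift, or ionization of the tertiary allyl–oxygen bond with recombination of the tight ion pair at the unhindered CH2 terminus, should form the C4–CH2 bond with allylic transposition and leave the methyl on O3. The closest known reactions are the aza-Claisen rearrangement of aryne adducts of tertiary allylamines, the [2,3] shift of aryne-derived allyl sulfonium ylides and the ring opening of cyclic ethers through aryne-derived aryl oxonium ions. No ring closes and no stereocenter forms. The step needs site selectivity in the oxygen addition, which the C5 methoxyl secures, and it needs the allyl shift to outrun protonation of the aryl anion, internal β-elimination to isoprene and the aryne ene reaction; 15 as the only solvent, crown-solubilized CsF without a protic or C–H acidic cosolvent, and the lack of allylic hydrogens in 15 are meant to secure this.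

Step 12
Reactants: 18 1,3-dimethoxy-5-{2-[2-methoxy-3-(MOM-oxy)-4-(SEM-oxy)phenyl]ethyl}-2-(3-methylbut-2-en-1-yl)benzene
Product: 19 4-{2-[3,5-dimethoxy-4-(3-methylbut-2-en-1-yl)phenyl]ethyl}-3-methoxy-2-(MOM-oxy)phenol
Conditions: TBAF (5 equiv), THF/DMPU, 70 °C; aqueous work-up
Reagents that add atoms: none
Why: Fluoride-induced fragmentation of the SEM ether (attack at silicon, loss of ethene and formaldehyde) frees only the 4'-phenol, since the MOM ether, the aryl methyl ethers and the prenyl group do not react with fluoride.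

Step 13
Reactants: 19 4-{2-[3,5-dimethoxy-4-(3-methylbut-2-en-1-yl)phenyl]ethyl}-3-methoxy-2-(MOM-oxy)phenol
Product: 20 4-{2-[3,5-dimethoxy-4-(3-methylbut-2-en-1-yl)phenyl]ethyl}-3-methoxy-2-(MOM-oxy)phenyl acetate
Conditions: Ac2O, pyridine, DMAP (cat.), CH2Cl2, 0 °C → rt
Reagents that add atoms: acetic anhydride, CC(=O)OC(C)=O
Why: DMAP-catalysed O-acylation of the only free hydroxyl places the acetate on O4' without any site selectivity being required.

Step 14
Reactants: 20 4-{2-[3,5-dimethoxy-4-(3-methylbut-2-en-1-yl)phenyl]ethyl}-3-methoxy-2-(MOM-oxy)phenyl acetate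
Product: 22 4-{2-[3,5-dimethoxy-4-(3-methylbut-2-en-1-yl)phenyl]ethyl}-2-hydroxy-3-methoxyphenyl acetate, via aryl trimethylsilyl ether 21 (not isolated)
Conditions: TMSOTf, 2,2'-bipyridyl, MeCN, 0 °C → rt; then H2O, rt
Reagents that add atoms: none
Why: Silyl-triflate-mediated cleavage of an aromatic MOM ether, in which the TMSOTf–bipyridyl pair converts the acetal into the aryl trimethylsilyl ether that water then hydrolyses near neutral pH, so that in the absence of free Brønsted acid or base the neighbouring aryl acetate should neither migrate nor hydrolyse and the prenyl alkene should not be protonated.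

**Compound list**

1 | 2,3,4-trihydroxybenzaldehyde | O=Cc1ccc(O)c(O)c1O | starting material
2 | 2,3-dihydroxy-4-(SEM-oxy)benzaldehyde | O=Cc1ccc(OCOCC[Si](C)(C)C)c(O)c1O | intermediate
3 | 2-hydroxy-3-(MOM-oxy)-4-(SEM-oxy)benzaldehyde | O=Cc1ccc(OCOCC[Si](C)(C)C)c(OCOC)c1O | intermediate
4 | 2-methoxy-3-(MOM-oxy)-4-(SEM-oxy)benzaldehyde | COCOc1c(OCOCC[Si](C)(C)C)ccc(C=O)c1OC | intermediate
5 | 1-ethenyl-2-methoxy-3-(MOM-oxy)-4-(SEM-oxy)benzene | C=Cc1ccc(OCOCC[Si](C)(C)C)c(OCOC)c1OC | intermediate
6 | 3-bromo-5-methoxyphenol | COc1cc(O)cc(Br)c1 | starting material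
7 | 3-bromo-5-methoxyphenyl N,N-diethylcarbamate | CCN(CC)C(=O)Oc1cc(Br)cc(OC)c1 | intermediate
8 | 9-{2-[2-methoxy-3-(MOM-oxy)-4-(SEM-oxy)phenyl]ethyl}-9-borabicyclo[3.3.1]nonane | COCOc1c(OCOCC[Si](C)(C)C)ccc(CCB2C3CCCC2CCC3)c1OC | intermediate
9 | 3-methoxy-5-{2-[2-methoxy-3-(MOM-oxy)-4-(SEM-oxy)phenyl]ethyl}phenyl N,N-diethylcarbamate | CCN(CC)C(=O)Oc1cc(OC)cc(CCc2ccc(OCOCC[Si](C)(C)C)c(OCOC)c2OC)c1 | intermediate
10 | 2-lithio derivative of 9 (lithium on the ring A carbon between the carbamate and the methoxyl) | CCN(CC)C(=O)Oc1cc(CCc2ccc(OCOCC[Si](C)(C)C)c(OCOC)c2OC)cc(OC)c1[Li] | intermediate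
11 | 3-methoxy-5-{2-[2-methoxy-3-(MOM-oxy)-4-(SEM-oxy)phenyl]ethyl}-2-(trimethylsilyl)phenyl N,N-diethylcarbamate | CCN(CC)C(=O)Oc1cc(CCc2ccc(OCOCC[Si](C)(C)C)c(OCOC)c2OC)cc(OC)c1[Si](C)(C)C | intermediate
12 | 3-methoxy-5-{2-[2-methoxy-3-(MOM-oxy)-4-(SEM-oxy)phenyl]ethyl}-2-(trimethylsilyl)phenol | COc1cc(CCc2ccc(OCOCC[Si](C)(C)C)c(OCOC)c2OC)cc(O)c1[Si](C)(C)C | intermediate
13 | 3-methoxy-5-{2-[2-methoxy-3-(MOM-oxy)-4-(SEM-oxy)phenyl]ethyl}-2-(trimethylsilyl)phenyl trifluoromethanesulfonate | COc1cc(CCc2ccc(OCOCC[Si](C)(C)C)c(OCOC)c2OC)cc(OS(=O)(=O)C(F)(F)F)c1[Si](C)(C)C | intermediate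
14 | 2-methylbut-3-en-2-ol | CC(C)(O)C=C | starting material
15 | 3-methoxy-3-methylbut-1-ene | COC(C)(C)C=C | intermediate
16 | 3-methoxy-5-{2-[2-methoxy-3-(MOM-oxy)-4-(SEM-oxy)phenyl]ethyl}-1,2-didehydrobenzene (aryne, triple bond between ring A C3 and C4) | COC1=CC(CCc2ccc(OCOCC[Si](C)(C)C)c(OCOC)c2OC)=CC#C1 | intermediate
17 | zwitterion with a methyl(2-methylbut-3-en-2-yl)oxonium group on ring A C3 and the aryl anion on C4 | COc1cc(CCc2ccc(OCOCC[Si](C)(C)C)c(OCOC)c2OC)cc([O+](C)C(C)(C)C=C)[c-]1 | intermediate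
18 | 1,3-dimethoxy-5-{2-[2-methoxy-3-(MOM-oxy)-4-(SEM-oxy)phenyl]ethyl}-2-(3-methylbut-2-en-1-yl)benzene | COc1cc(CCc2ccc(OCOCC[Si](C)(C)C)c(OCOC)c2OC)cc(OC)c1CC=C(C)C | intermediate
19 | 4-{2-[3,5-dimethoxy-4-(3-methylbut-2-en-1-yl)phenyl]ethyl}-3-methoxy-2-(MOM-oxy)phenol | COc1cc(CCc2ccc(O)c(OCOC)c2OC)cc(OC)c1CC=C(C)C | intermediate
20 | 4-{2-[3,5-dimethoxy-4-(3-methylbut-2-en-1-yl)phenyl]ethyl}-3-methoxy-2-(MOM-oxy)phenyl acetate | COc1cc(CCc2ccc(OC(C)=O)c(OCOC)c2OC)cc(OC)c1CC=C(C)C | intermediate
21 | 4-{2-[3,5-dimethoxy-4-(3-methylbut-2-en-1-yl)phenyl]ethyl}-3-methoxy-2-(trimethylsilyloxy)phenyl acetate | COc1cc(CCc2ccc(OC(C)=O)c(O[Si](C)(C)C)c2OC)cc(OC)c1CC=C(C)C | intermediate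
22 | 4-{2-[3,5-dimethoxy-4-(3-methylbut-2-en-1-yl)phenyl]ethyl}-2-hydroxy-3-methoxyphenyl acetate | COc1cc(CCc2ccc(OC(C)=O)c(O)c2OC)cc(OC)c1CC=C(C)C | target

**Step count and risk**

Total steps: 14. Longest linear sequence: 12 steps (steps 1–4, 6–9 and 11–14, from 1 to 22).

Steps most likely to fail:

1. Step 11 (proposed new method). The zwitterion may be diverted before the allyl shift: the aryl anion may capture a proton, remove a methyl hydrogen of the tertiary allyl group with release of isoprene, or the oxygen addition may revert so that the aryne is consumed by itself; recombination at the tertiary terminus would give the reverse-prenyl isomer. The fallback uses known chemistry and sets out from 9. Ortho-lithiation as in step 7 (s-BuLi, TMEDA, THF, −78 °C), transmetalation with CuBr·SMe2 and allylation with prenyl bromide should give 3-methoxy-5-{2-[2-methoxy-3-(MOM-oxy)-4-(SEM-oxy)phenyl]ethyl}-2-(3-methylbut-2-en-1-yl)phenyl N,N-diethylcarbamate F1. Reduction with LiAlH4 in THF at 65 °C should give 3-methoxy-5-{2-[2-methoxy-3-(MOM-oxy)-4-(SEM-oxy)phenyl]ethyl}-2-(3-methylbut-2-en-1-yl)phenol F2, and Williamson methylation (MeI, K2CO3, DMF) brings the route back at 18.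

2. Step 14. During acetal cleavage the acetyl group may move to the newly freed neighbouring oxygen or be lost. The fallback sets out from 19 and reverses the order of the last two operations. The MOM ether is cleaved while no ester is present (aq HCl, MeOH, 40 °C) to give 4-{2-[3,5-dimethoxy-4-(3-methylbut-2-en-1-yl)phenyl]ethyl}-3-methoxybenzene-1,2-diol F3. Monoacetylation with one equivalent of Ac2O and pyridine in CH2Cl2 at −20 °C should then occur at the less hindered 4'-hydroxyl, the 3'-hydroxyl being flanked by the 2'-methoxyl and hydrogen-bonded to it, and returns to the route at 22.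

3. Step 1. Alkylation may not stop at one phenol or may take place on O3, that is, loss of site control among three hydroxyls. The fallback sets out from 1 and masks O3 and O4 together first. Heating with dichlorodiphenylmethane (neat, 160 °C) should give the ketal 4-hydroxy-2,2-diphenyl-1,3-benzodioxole-5-carbaldehyde F4, and methylation of the chelated phenol (MeI, K2CO3, DMF) gives 4-methoxy-2,2-diphenyl-1,3-benzodioxole-5-carbaldehyde F5. Hydrolysis in aqueous acetic acid at reflux releases 3,4-dihydroxy-2-methoxybenzaldehyde F6. Only two phenols now remain and the one para to the formyl group is far more acidic, so SEMCl with K2CO3 in acetone should give 3-hydroxy-2-methoxy-4-(SEM-oxy)benzaldehyde F7. MOMCl with i-Pr2NEt in CH2Cl2 then rejoins the route at 4.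

**Further compounds**

F1 | step 11 | 3-methoxy-5-{2-[2-methoxy-3-(MOM-oxy)-4-(SEM-oxy)phenyl]ethyl}-2-(3-methylbut-2-en-1-yl)phenyl N,N-diethylcarbamate | CCN(CC)C(=O)Oc1cc(CCc2ccc(OCOCC[Si](C)(C)C)c(OCOC)c2OC)cc(OC)c1CC=C(C)C
F2 | step 11 | 3-methoxy-5-{2-[2-methoxy-3-(MOM-oxy)-4-(SEM-oxy)phenyl]ethyl}-2-(3-methylbut-2-en-1-yl)phenol | COc1cc(CCc2ccc(OCOCC[Si](C)(C)C)c(OCOC)c2OC)cc(O)c1CC=C(C)C
F3 | step 14 | 4-{2-[3,5-dimethoxy-4-(3-methylbut-2-en-1-yl)phenyl]ethyl}-3-methoxybenzene-1,2-diol | COc1cc(CCc2ccc(O)c(O)c2OC)cc(OC)c1CC=C(C)C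
F4 | step 1 | 4-hydroxy-2,2-diphenyl-1,3-benzodioxole-5-carbaldehyde | O=Cc1ccc2OC(c3ccccc3)(c3ccccc3)Oc2c1O
F5 | step 1 | 4-methoxy-2,2-diphenyl-1,3-benzodioxole-5-carbaldehyde | COc1c(C=O)ccc2OC(c3ccccc3)(c3ccccc3)Oc12
F6 | step 1 | 3,4-dihydroxy-2-methoxybenzaldehyde | COc1c(C=O)ccc(O)c1O
F7 | step 1 | 3-hydroxy-2-methoxy-4-(SEM-oxy)benzaldehyde | COc1c(C=O)ccc(OCOCC[Si](C)(C)C)c1O
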